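**Plan**

- Retrosynthesis: unmask the two phenols (silyl ethers), then cut the ring bond between O1 and the aryl-bearing C2 (O9'–C7 in lignan numbering), which opens the tetrahydrofuran to a 4-hydroxybutyl mono-ester. Cut the ester C–O bond to a C2-symmetric (2S,3S)-2,3-dibenzylbutane-1,4-diol plus (R)-2-methylbutanoic acid, then the central C8–C8' bond to two identical 3-arylpropanoyl units.
- Forward: protected dihydroferulic acid on an (R)-oxazolidinone is dimerized by oxidative enolate coupling and reduced to the diol. Mono-acylation breaks the symmetry, the only ring is closed last, and the silyl groups are removed.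
- Enabling feature: in the mono-ester the benzylic C7–H2 lies δ to the one free hydroxyl (O–C9'–C8'–C8–C7), while the other benzylic CH2 (C7') is only β. An oxygen radical on O9' therefore reaches exactly the hydrogen whose carbon becomes C2 of the tetrahydrofuran ring (O1, C2, C3, C4, C5).
- Stereochemistry: C8 and C8' (ring C3, C4) come from the auxiliary in the homocoupling; C7 (ring C2) comes from substrate control in the ring closure; the acyl stereocenter is purchased.

Key step: step 6

Remark: lignan numbering is used for positions (C7/C7' benzylic, C8/C8' stereocenters, C9/C9' oxygen-bearing carbons, primed atoms in the benzyl half), and (R)-2-methylbutanoic acid is taken as a purchased enantiopure acid.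

**Route**

Step 1
Reactants: 1 3-(4-hydroxy-3-methoxyphenyl)propanoic acid
Product: 3 3-[3-methoxy-4-(triisopropylsilyloxy)phenyl]propanoic acid, via bis-silylated silyl ester 2 (not isolated)
Conditions: TIPSCl (2.3 equiv), imidazole, DMF, 20 °C; then K2CO3, MeOH/THF/H2O, 20 °C; dilute HCl work-up to pH 4
Reagents that add atoms: triisopropylsilyl chloride, CC(C)[Si](Cl)(C(C)C)C(C)C
Why: Imidazole-mediated silylation caps both the phenol and the acid, and mild carbonate hydrolysis then frees only the far more labile silyl ester, leaving the phenol as an aryl TIPS ether that tolerates base, hydride and Lewis acid; no stereocenter is involved.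

Step 2
Reactants: 3 3-[3-methoxy-4-(triisopropylsilyloxy)phenyl]propanoic acid; 4 (R)-4-isopropyl-2-oxazolidinone
Product: 6 (4R)-4-isopropyl-3-{3-[3-methoxy-4-(triisopropylsilyloxy)phenyl]propanoyl}oxazolidin-2-one, via mixed pivalic anhydride 5 (not isolated)
Conditions: PivCl, Et3N, THF, −20 °C; then 4, LiCl, −20 → 20 °C
Reagents that add atoms: none
Why: N-acylation of an Evans oxazolidinone through the mixed pivalic anhydride with LiCl/Et3N activation is a standard method and installs the (R)-auxiliary that will control both C8 and C8'.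

Step 3
Reactants: 6 (4R)-4-isopropyl-3-{3-[3-methoxy-4-(triisopropylsilyloxy)phenyl]propanoyl}oxazolidin-2-one (two molecules)
Product: 8 (4R,4'R)-3,3'-{(2S,3S)-2,3-bis[3-methoxy-4-(triisopropylsilyloxy)benzyl]butanedioyl}bis(4-isopropyloxazolidin-2-one), via lithium Z-enolate 7 (not isolated)
Conditions: LiN(iPr)2, THF, −78 °C; then TiCl4, −78 → 0 °C
Reagents that add atoms: none
Why: Oxidative homocoupling of the chelated Z-enolate of an Evans imide, in which one-electron oxidation by TiCl4 (tetravalent to trivalent titanium) gives α-acyl radicals that join C8 to C8', each new center forming on the enolate face opposite the isopropyl group of its own (R)-auxiliary to give the C2-symmetric (2S,3S) dimer, a reaction type precedented for 3-arylpropanoyl oxazolidinones in dibenzylbutane lignan work.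

Step 4
Reactants: 8 (4R,4'R)-3,3'-{(2S,3S)-2,3-bis[3-methoxy-4-(triisopropylsilyloxy)benzyl]butanedioyl}bis(4-isopropyloxazolidin-2-one)
Product: 9 (2S,3S)-2,3-bis[3-methoxy-4-(triisopropylsilyloxy)benzyl]butane-1,4-diol
Conditions: LiBH4, MeOH (additive), THF, 0 → 20 °C
Reagents that add atoms: none
Why: Reductive cleavage of N-acyl oxazolidinones with LiBH4 gives the primary alcohols without touching the α-stereocenters or the aryl silyl ethers and returns the auxiliary.

Step 5
Reactants: 9 (2S,3S)-2,3-bis[3-methoxy-4-(triisopropylsilyloxy)benzyl]butane-1,4-diol; 10 (R)-2-methylbutanoic acid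
Product: 12 (2S,3S)-4-hydroxy-2,3-bis[3-methoxy-4-(triisopropylsilyloxy)benzyl]butyl (2R)-2-methylbutanoate, via O-acylisourea 11 (not isolated)
Conditions: 9 (2 equiv), 10 (1 equiv), DCC, DMAP (cat.), CH2Cl2, 0 → 20 °C; unreacted 9 recovered
Reagents that add atoms: none
Why: Steglich esterification in which the two hydroxyls of C2-symmetric 9 are homotopic, so mono-acylation can give only one compound, the excess of diol holds back the diester and is recovered, and the α-stereocenter of the branched aliphatic acid is not at risk under carbodiimide/DMAP activation at 0 °C.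

Step 6
Reactants: 12 (2S,3S)-4-hydroxy-2,3-bis[3-methoxy-4-(triisopropylsilyloxy)benzyl]butyl (2R)-2-methylbutanoate
Product: 15 [(2R,3S,4S)-4-[3-methoxy-4-(triisopropylsilyloxy)benzyl]-2-[3-methoxy-4-(triisopropylsilyloxy)phenyl]tetrahydrofuran-3-yl]methyl (2R)-2-methylbutanoate, via alkyl hypoiodite 13 (not isolated), via benzylic iodide 14 (not isolated)
Conditions: PhI(OAc)2 (1.3 equiv), I2 (0.6 equiv), cyclohexane/CH2Cl2 (4:1), tungsten-lamp irradiation, 20 °C, short reaction time
Reagents that add atoms: none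
Why: PhI(OAc)2 and I2 form acetyl hypoiodite, which turns the free C9' hydroxyl into hypoiodite 13; light cleaves the O–I bond, the alkoxy radical takes the benzylic hydrogen at C7 through a six-membered transition state (1,5-hydrogen atom transfer), iodine traps the benzylic radical as 14, and this labile para-silyloxybenzylic iodide ionizes and is captured by the hydroxyl oxygen, the HI released being reoxidized by the hypervalent iodine reagent. The closest known reaction type is the Suárez hypoiodite cyclization of alcohols to tetrahydrofurans (a Hofmann–Löffler–Freytag-type remote functionalization), established for 4-arylbutan-1-ols. The tetrahydrofuran ring closes by 5-exo attack of oxygen on the benzylic carbon (5-exo-tet on the iodide or its ion pair). The new stereocenter C7 (ring C2, R) is set by substrate control: C8 and C8' already carry cis CH2O-acyl and CH2Ar groups, so the aryl group should take the face trans to the C8 substituent to avoid an all-cis trisubstituted ring, and the electron-rich benzylic C–O bond can re-ionize in the mildly acidic medium toward this more stable trans isomer. Site selectivity between the two identical benzylic CH2 groups is secured by geometry, because only C7–H is δ to the oxygen radical whereas C7'–H is β (a 1,4-shift through a strained five-membered transition state), and the other δ position, C9–H, is deactivated by its acyloxy group. Chemoselectivity against ring iodination, attack of the oxygen radical on the neighbouring arene (chroman formation) and β-scission rests on the speed of benzylic 1,5-transfer, a non-polar medium, sub-stoichiometric iodine and short irradiation.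

Step 7
Reactants: 15 [(2R,3S,4S)-4-[3-methoxy-4-(triisopropylsilyloxy)benzyl]-2-[3-methoxy-4-(triisopropylsilyloxy)phenyl]tetrahydrofuran-3-yl]methyl (2R)-2-methylbutanoate
Product: 16 [(2R,3S,4S)-4-(4-hydroxy-3-methoxybenzyl)-2-(4-hydroxy-3-methoxyphenyl)tetrahydrofuran-3-yl]methyl (2R)-2-methylbutanoate
Conditions: Bu4NF (2.5 equiv), AcOH (2.5 equiv), THF, 0 °C
Reagents that add atoms: none
Why: Fluoride cleavage of aryl silyl ethers, buffered with acetic acid so that the phenoxides cannot attack the ester or epimerize its α-center, should leave the alkyl ester and the benzylic ether untouched.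

**Compound list**

1 | 3-(4-hydroxy-3-methoxyphenyl)propanoic acid (dihydroferulic acid) | OC(=O)CCc1ccc(O)c(OC)c1 | starting material
2 | triisopropylsilyl 3-[3-methoxy-4-(triisopropylsilyloxy)phenyl]propanoate (formed in the flask) | CC(C)[Si](C(C)C)(C(C)C)OC(=O)CCc1ccc(O[Si](C(C)C)(C(C)C)C(C)C)c(OC)c1 | intermediate
3 | 3-[3-methoxy-4-(triisopropylsilyloxy)phenyl]propanoic acid | OC(=O)CCc1ccc(O[Si](C(C)C)(C(C)C)C(C)C)c(OC)c1 | intermediate
4 | (R)-4-isopropyl-2-oxazolidinone | CC(C)[C@@H]1COC(=O)N1 | starting material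
5 | mixed anhydride of 3 with pivalic acid (formed in the flask) | CC(C)(C)C(=O)OC(=O)CCc1ccc(O[Si](C(C)C)(C(C)C)C(C)C)c(OC)c1 | intermediate
6 | (4R)-4-isopropyl-3-{3-[3-methoxy-4-(triisopropylsilyloxy)phenyl]propanoyl}oxazolidin-2-one | CC(C)[C@@H]1COC(=O)N1C(=O)CCc1ccc(O[Si](C(C)C)(C(C)C)C(C)C)c(OC)c1 | intermediate
7 | lithium Z-enolate of 6 (formed in the flask) | [Li]O/C(=C\Cc1ccc(O[Si](C(C)C)(C(C)C)C(C)C)c(OC)c1)N1[C@H](C(C)C)COC1=O | intermediate
8 | (4R,4'R)-3,3'-{(2S,3S)-2,3-bis[3-methoxy-4-(triisopropylsilyloxy)benzyl]butanedioyl}bis(4-isopropyloxazolidin-2-one) | CC(C)[C@@H]1COC(=O)N1C(=O)[C@@H](Cc1ccc(O[Si](C(C)C)(C(C)C)C(C)C)c(OC)c1)[C@H](Cc1ccc(O[Si](C(C)C)(C(C)C)C(C)C)c(OC)c1)C(=O)N1[C@H](C(C)C)COC1=O | intermediate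
9 | (2S,3S)-2,3-bis[3-methoxy-4-(triisopropylsilyloxy)benzyl]butane-1,4-diol | OC[C@@H](Cc1ccc(O[Si](C(C)C)(C(C)C)C(C)C)c(OC)c1)[C@H](Cc1ccc(O[Si](C(C)C)(C(C)C)C(C)C)c(OC)c1)CO | intermediate
10 | (R)-2-methylbutanoic acid | CC[C@@H](C)C(=O)O | starting material
11 | O-acylisourea from 10 and DCC (formed in the flask) | CC[C@@H](C)C(=O)OC(=NC1CCCCC1)NC1CCCCC1 | intermediate
12 | (2S,3S)-4-hydroxy-2,3-bis[3-methoxy-4-(triisopropylsilyloxy)benzyl]butyl (2R)-2-methylbutanoate | CC[C@@H](C)C(=O)OC[C@@H](Cc1ccc(O[Si](C(C)C)(C(C)C)C(C)C)c(OC)c1)[C@H](Cc1ccc(O[Si](C(C)C)(C(C)C)C(C)C)c(OC)c1)CO | intermediate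
13 | alkyl hypoiodite of 12 at O9' (formed in the flask) | CC[C@@H](C)C(=O)OC[C@@H](Cc1ccc(O[Si](C(C)C)(C(C)C)C(C)C)c(OC)c1)[C@H](Cc1ccc(O[Si](C(C)C)(C(C)C)C(C)C)c(OC)c1)COI | intermediate
14 | C7 benzylic iodide of 12, both C7 epimers (formed in the flask) | CC[C@@H](C)C(=O)OC[C@@H](C(I)c1ccc(O[Si](C(C)C)(C(C)C)C(C)C)c(OC)c1)[C@H](Cc1ccc(O[Si](C(C)C)(C(C)C)C(C)C)c(OC)c1)CO | intermediate
15 | [(2R,3S,4S)-4-[3-methoxy-4-(triisopropylsilyloxy)benzyl]-2-[3-methoxy-4-(triisopropylsilyloxy)phenyl]tetrahydrofuran-3-yl]methyl (2R)-2-methylbutanoate | CC[C@@H](C)C(=O)OC[C@@H]1[C@H](Cc2ccc(O[Si](C(C)C)(C(C)C)C(C)C)c(OC)c2)CO[C@H]1c1ccc(O[Si](C(C)C)(C(C)C)C(C)C)c(OC)c1 | intermediate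
16 | [(2R,3S,4S)-4-(4-hydroxy-3-methoxybenzyl)-2-(4-hydroxy-3-methoxyphenyl)tetrahydrofuran-3-yl]methyl (2R)-2-methylbutanoate | CC[C@@H](C)C(=O)OC[C@@H]1[C@H](Cc2ccc(O)c(OC)c2)CO[C@H]1c1ccc(O)c(OC)c1 | target

**Step count and risks**

Total steps: 7. Longest linear sequence: 7 (from 1; compounds 4 and 10 are purchased).

Steps most likely to fail:

1. Step 6. The electron-rich, silyloxy/methoxy-substituted rings may be iodinated by acetyl hypoiodite, the oxygen radical may add to the neighbouring arene instead of abstracting hydrogen, or the closure may give poor facial selectivity at C7. Fallback: the closure is moved to a two-electron, phenol-driven pathway. Compound 12 is desilylated (Bu4NF/AcOH, THF, 0 °C) to (2S,3S)-4-hydroxy-2,3-bis(4-hydroxy-3-methoxybenzyl)butyl (2R)-2-methylbutanoate F1. F1 is oxidized with DDQ (1.0 equiv, 1,4-dioxane, 10–20 °C) to the C7 para-quinone methide F2 (not isolated), whose exocyclic carbon is captured 5-exo-trig by the C9' hydroxyl, trans to the C8 substituent, to give 16 directly. The quinone methide that forms on the other ring cannot close a five-membered ring, so by design no more than about half of the material can follow the productive path; this fallback trades yield for established phenol-to-quinone-methide chemistry. It sets out from 12 and returns at 16.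

2. Step 3. The radical dimerization may give low conversion or erode diastereoselectivity (meso-type dimer), and TiCl4 may partly cleave the aryl silyl ethers. Fallback: the two halves are joined stepwise on a lactone, setting out from 6 and returning at 9.
   - The sodium enolate of 6 (NaN(SiMe3)2, THF, −78 °C) is alkylated with purchased tert-butyl bromoacetate, anti to the auxiliary substituent, to give tert-butyl (3S)-3-[3-methoxy-4-(triisopropylsilyloxy)benzyl]-4-[(4R)-4-isopropyl-2-oxooxazolidin-3-yl]-4-oxobutanoate F3.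
   - LiBH4 reduces the imide to tert-butyl (3S)-4-hydroxy-3-[3-methoxy-4-(triisopropylsilyloxy)benzyl]butanoate F4, and TsOH (cat.) in toluene closes it to (4S)-4-[3-methoxy-4-(triisopropylsilyloxy)benzyl]dihydrofuran-2(3H)-one F5.
   - The electrophile is made from purchased vanillin: TIPSCl/imidazole gives 3-methoxy-4-(triisopropylsilyloxy)benzaldehyde F6, NaBH4 gives [3-methoxy-4-(triisopropylsilyloxy)phenyl]methanol F7, and PBr3 gives [4-(bromomethyl)-2-methoxyphenoxy]triisopropylsilane F8.
   - The lithium enolate of F5 (LiN(iPr)2, THF, −78 °C) is alkylated with F8 anti to the existing benzyl group to give (3S,4S)-3,4-bis[3-methoxy-4-(triisopropylsilyloxy)benzyl]dihydrofuran-2(3H)-one F9, and LiAlH4 (THF, 0 °C) reduces F9 to 9.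

3. Step 4. Hydride may attack the ring carbonyl of the auxiliary in this doubly α-branched, crowded bis-imide (endocyclic cleavage), or reduction may stall after one imide. Fallback: hydrolysis then reduction in place of direct reductive cleavage. Compound 8 is hydrolysed with LiOH/H2O2 (THF/H2O, 0 °C) to (2S,3S)-2,3-bis[3-methoxy-4-(triisopropylsilyloxy)benzyl]butanedioic acid F10, and F10 is reduced with BH3·SMe2 (THF, 0 → 20 °C). It sets out from 8 and returns at 9.

**Further compounds**

F1 | step 6 | (2S,3S)-4-hydroxy-2,3-bis(4-hydroxy-3-methoxybenzyl)butyl (2R)-2-methylbutanoate | CC[C@@H](C)C(=O)OC[C@@H](Cc1ccc(O)c(OC)c1)[C@H](Cc1ccc(O)c(OC)c1)CO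
F2 | step 6 | C7 para-quinone methide of F1 (not isolated) | CC[C@@H](C)C(=O)OC[C@@H](C=C1C=CC(=O)C(OC)=C1)[C@H](Cc1ccc(O)c(OC)c1)CO
F3 | step 3 | tert-butyl (3S)-3-[3-methoxy-4-(triisopropylsilyloxy)benzyl]-4-[(4R)-4-isopropyl-2-oxooxazolidin-3-yl]-4-oxobutanoate | CC(C)[C@@H]1COC(=O)N1C(=O)[C@@H](Cc1ccc(O[Si](C(C)C)(C(C)C)C(C)C)c(OC)c1)CC(=O)OC(C)(C)C
F4 | step 3 | tert-butyl (3S)-4-hydroxy-3-[3-methoxy-4-(triisopropylsilyloxy)benzyl]butanoate | OC[C@@H](Cc1ccc(O[Si](C(C)C)(C(C)C)C(C)C)c(OC)c1)CC(=O)OC(C)(C)C
F5 | step 3 | (4S)-4-[3-methoxy-4-(triisopropylsilyloxy)benzyl]dihydrofuran-2(3H)-one | O=C1C[C@H](Cc2ccc(O[Si](C(C)C)(C(C)C)C(C)C)c(OC)c2)CO1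
F6 | step 3 | 3-methoxy-4-(triisopropylsilyloxy)benzaldehyde | O=Cc1ccc(O[Si](C(C)C)(C(C)C)C(C)C)c(OC)c1
F7 | step 3 | [3-methoxy-4-(triisopropylsilyloxy)phenyl]methanol | OCc1ccc(O[Si](C(C)C)(C(C)C)C(C)C)c(OC)c1
F8 | step 3 | [4-(bromomethyl)-2-methoxyphenoxy]triisopropylsilane | BrCc1ccc(O[Si](C(C)C)(C(C)C)C(C)C)c(OC)c1
F9 | step 3 | (3S,4S)-3,4-bis[3-methoxy-4-(triisopropylsilyloxy)benzyl]dihydrofuran-2(3H)-one | O=C1[C@@H](Cc2ccc(O[Si](C(C)C)(C(C)C)C(C)C)c(OC)c2)[C@H](Cc2ccc(O[Si](C(C)C)(C(C)C)C(C)C)c(OC)c2)CO1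
F10 | step 4 | (2S,3S)-2,3-bis[3-methoxy-4-(triisopropylsilyloxy)benzyl]butanedioic acid | OC(=O)[C@@H](Cc1ccc(O[Si](C(C)C)(C(C)C)C(C)C)c(OC)c1)[C@H](Cc1ccc(O[Si](C(C)C)(C(C)C)C(C)C)c(OC)c1)C(=O)O
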